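**Plan**

Numbering: lactone ring O1, C2–C6; side chain from the ketone C1' to the end of the ethyl group C12', with methyls on C4' and C10' and the carboxyl on C8'.
Retrosynthetic cuts, in order: the C8' ester protecting group; C3–C1' (acyl transfer onto a preformed pyran-2,4-dione); the C1' carboxyl, unmasked from an isopropylidene alkene; C8'–CO2H together with C9'–H; C7'–C8'; then C6'=C7' and C9'≡C8', each a one-carbon olefination of a chiral-pool aldehyde.
Forward: the C1'–C7' alkenyl iodide and the C8'–C12' alkyne unit are joined at C7'–C8' to an (E)-enyne, the enyne is hydrocarboxylated, the far alkene is cleaved to the C1' acid, and this acid is attached to C3 of the lactone. The lactone is the only ring and is made separately by Claisen condensation and O1–C2 lactonisation.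
Enabling feature: on the C8'=C9' double bond the carboxyl (on C8') and the hydrogen (on C9') are cis, C8' also bears the alkenyl carbon C7' and C9' the branched carbon C10'. The acid therefore corresponds to a syn addition of H and CO2H across a C8'≡C9' alkyne.
Stereochemistry: C4' comes from (R)-citronellal, C10' from (S)-2-methylbutan-1-ol and C6 from methyl (R)-3-hydroxybutanoate; the E geometry at C6'=C7' from the Takai reaction and the C8'=C9' geometry from the syn hydrometalation.

Key step: step 5

Assumption: the 3-acyl pyran-2,4-dione is written as the 4-hydroxy enol tautomer of the target SMILES; its tautomers interconvert freely and count as one compound.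

**Route**

Step 1
Reactants: 1 (R)-citronellal
Product: 2 (1E,4R)-1-iodo-4,8-dimethylnona-1,7-diene
Conditions: CrCl2 (6 equiv), CHI3 (2 equiv), THF/1,4-dioxane, 0 °C to rt
Reagents that add atoms: iodoform, IC(I)I
Why: Takai iodo-olefination, in which the geminal dichromium species formed from CHI3 and divalent chromium adds to the aldehyde and eliminates to the E-alkenyl iodide, while the β-stereocentre and the trisubstituted alkene are not involved.

Step 2
Reactants: 3 (S)-2-methylbutan-1-ol
Product: 4 (S)-2-methylbutanal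
Conditions: TEMPO (1 mol %), KBr (10 mol %), aq NaOCl (1.1 equiv, NaHCO3 buffer), CH2Cl2, 0 °C
Reagents that add atoms: none
Why: Anelli oxidation (oxoammonium catalysis) stops at the aldehyde in a cold buffered two-phase system, conditions under which an α-methyl aldehyde of this kind should keep its configuration; the volatile aldehyde is used at once as a dried CH2Cl2 solution.

Step 3
Reactants: 4 (S)-2-methylbutanal
Product: 5 (S)-1,1-dibromo-3-methylpent-1-ene
Conditions: CBr4, PPh3, Zn dust, CH2Cl2, rt (ylide pre-formed), then 4, 0 °C to rt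
Reagents that add atoms: carbon tetrabromide, BrC(Br)(Br)Br
Why: Dibromo-olefination (first stage of the Corey–Fuchs reaction) with the zinc-modified reagent is a neutral Wittig reaction, so the α-stereocentre should not be enolised.

Step 4
Reactants: 5 (S)-1,1-dibromo-3-methylpent-1-ene; 2 (1E,4R)-1-iodo-4,8-dimethylnona-1,7-diene
Product: 8 (6R,8E,12S)-2,6,12-trimethyltetradeca-2,8-dien-10-yne, via lithium acetylide 6 (not isolated), via alkynylzinc bromide 7 (not isolated)
Conditions: n-BuLi (2.05 equiv), THF, −78 to 0 °C; ZnBr2, 0 °C; then 2, Pd(PPh3)4 (5 mol %), rt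
Reagents that add atoms: none
Why: The second stage of the Corey–Fuchs reaction (bromine–lithium exchange, 1,2-shift, deprotonation) gives the acetylide without isolation of the volatile alkyne, and Negishi sp–sp2 coupling on zerovalent palladium joins C7'–C8' with retention of the E geometry of the iodide.

Step 5
Reactants: 8 (6R,8E,12S)-2,6,12-trimethyltetradeca-2,8-dien-10-yne; 9 carbon dioxide
Product: 12 (2E,4S)-2-[(1E,4R)-4,8-dimethylnona-1,7-dien-1-yl]-4-methylhex-2-enoic acid, via dienylzirconocene chloride 10 (not isolated), via zirconocene carboxylate 11 (not isolated)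
Conditions: Cp2Zr(H)Cl (1.5 equiv), THF, rt then 40 °C; (IPr)CuCl (10 mol %; IPr = 1,3-bis(2,6-diisopropylphenyl)imidazol-2-ylidene), CO2 (1 atm), rt to 40 °C; 1 M HCl
Reagents that add atoms: carbon dioxide (compound 9), O=C=O
Why: Proposed new method: Cp2Zr(H)Cl adds across C8'≡C9' through a four-centre transition state, so the hydrogen on C9' and the zirconium on C8' are cis, and with a small excess of hydride at 40 °C the regioisomers should equilibrate towards zirconium on C8', which is flanked by the flat alkenyl carbon C7' and lies away from the α-branched C10'. The closest known reaction types are the hydrozirconation of unsymmetrical internal alkynes, which places zirconium on the less hindered carbon, and the copper–carbene-catalysed carboxylation of alkenylzirconium, alkenylboron and alkenylaluminium reagents with CO2; their combination on a 1,3-enyne with the metal on the inner diene carbon is the new element. The dienyl group is expected to pass to univalent copper with retention, CO2 to insert into the C8'–Cu bond with retention, and the copper carboxylate to hand the carboxylate back to zirconium, which frees the catalyst. No ring closes and no stereocentre is created; the C8'=C9' geometry (CO2H cis to H) follows from the syn addition. The step needs regioselectivity for zirconium on C8', which rests on the steric contrast between sec-butyl and alkenyl, and chemoselectivity for the alkyne over the 1,2-disubstituted and trisubstituted alkenes, which react far more slowly with Cp2Zr(H)Cl.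

Step 6
Reactants: 12 (2E,4S)-2-[(1E,4R)-4,8-dimethylnona-1,7-dien-1-yl]-4-methylhex-2-enoic acid
Product: 13 tert-butyl (2E,4S)-2-[(1E,4R)-4,8-dimethylnona-1,7-dien-1-yl]-4-methylhex-2-enoate
Conditions: O-tert-butyl-N,N'-diisopropylisourea (3 equiv), CH2Cl2, rt
Reagents that add atoms: O-tert-butyl-N,N'-diisopropylisourea, CC(C)N=C(NC(C)C)OC(C)(C)C
Why: Isourea esterification transfers the tert-butyl group to the carboxylate oxygen, so the hindrance of the α-substituted acid does not matter and no Lewis acid comes near the trisubstituted alkene.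

Step 7
Reactants: 13 tert-butyl (2E,4S)-2-[(1E,4R)-4,8-dimethylnona-1,7-dien-1-yl]-4-methylhex-2-enoate
Product: 14 tert-butyl (2E,4S)-2-[(1E,4R)-6-(3,3-dimethyloxiran-2-yl)-4-methylhex-1-en-1-yl]-4-methylhex-2-enoate (both epimers at the oxirane CH)
Conditions: mCPBA (1.05 equiv), NaHCO3, CH2Cl2, 0 °C
Reagents that add atoms: mCPBA, OOC(=O)c1cccc(Cl)c1
Why: Prilezhaev epoxidation should select the electron-rich trisubstituted alkene over the ester-bearing diene; the new oxirane stereocentre forms without control and is destroyed in step 8.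

Step 8
Reactants: 14 tert-butyl (2E,4S)-2-[(1E,4R)-6-(3,3-dimethyloxiran-2-yl)-4-methylhex-1-en-1-yl]-4-methylhex-2-enoate
Product: 16 tert-butyl (2E,4S)-4-methyl-2-[(1E,4R)-4-methyl-7-oxohept-1-en-1-yl]hex-2-enoate, via vicinal diol 15 (not isolated)
Conditions: H5IO6 (1.3 equiv), THF/H2O, 0 °C to rt
Reagents that add atoms: none
Why: Acid-promoted opening of the epoxide by water at the tertiary carbon and Malaprade glycol cleavage release acetone and leave the C1' aldehyde, whose oxygen is the former epoxide oxygen; the diene ester and the tert-butyl group should tolerate cold periodic acid.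

Step 9
Reactants: 16 tert-butyl (2E,4S)-4-methyl-2-[(1E,4R)-4-methyl-7-oxohept-1-en-1-yl]hex-2-enoate
Product: 17 (4R,6E,8E,10S)-8-(tert-butoxycarbonyl)-4,10-dimethyldodeca-6,8-dienoic acid
Conditions: NaClO2, NaH2PO4, 2-methyl-2-butene, t-BuOH/H2O, 0 °C to rt
Reagents that add atoms: sodium chlorite, [Na+].[O-]Cl=O
Why: Pinnick oxidation converts the aldehyde into the acid while 2-methyl-2-butene traps the hypochlorous acid, so the diene and the C4' stereocentre are left alone.

Step 10
Reactants: 18 methyl (R)-3-hydroxybutanoate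
Product: 19 tert-butyl (R)-5-hydroxy-3-oxohexanoate
Conditions: tert-butyl acetate, LiN(iPr)2 (LDA, 3.5 equiv each), THF, −78 to −20 °C; aq NH4Cl
Reagents that add atoms: tert-butyl acetate, CC(=O)OC(C)(C)C
Why: Crossed Claisen condensation with excess lithium enolate of tert-butyl acetate (the first equivalent deprotonates the hydroxyl) gives the δ-hydroxy-β-keto ester without touching the carbinol stereocentre.

Step 11
Reactants: 19 tert-butyl (R)-5-hydroxy-3-oxohexanoate
Product: 20 (R)-6-methyldihydro-2H-pyran-2,4(3H)-dione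
Conditions: TFA, CH2Cl2, 0 °C to rt
Reagents that add atoms: none
Why: Acidolysis of the tert-butyl ester and lactonisation of the δ-hydroxyl onto the carboxyl (6-exo-trig) close the O1–C2 bond, and C6 keeps its configuration because its C–O bond is not broken.

Step 12
Reactants: 17 (4R,6E,8E,10S)-8-(tert-butoxycarbonyl)-4,10-dimethyldodeca-6,8-dienoic acid; 20 (R)-6-methyldihydro-2H-pyran-2,4(3H)-dione
Product: 22 tert-butyl (2E,4S)-2-[(1E,4R)-7-[(6R)-4-hydroxy-6-methyl-2-oxo-5,6-dihydro-2H-pyran-3-yl]-4-methyl-7-oxohept-1-en-1-yl]-4-methylhex-2-enoate, via enol ester 21 (not isolated)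
Conditions: DCC (1.2 equiv), DMAP (1.2 equiv), CH2Cl2, 0 °C to rt
Reagents that add atoms: none
Why: Steglich O-acylation of the vinylogous acid followed by DMAP-mediated O-to-C acyl migration (Fries-type) should deliver the chelated 3-acyl-4-hydroxypyranone as the thermodynamic product, with no stereocentre involved.

Step 13
Reactants: 22 tert-butyl ester of the target
Product: 23 (2E,4S)-2-[(1E,4R)-7-[(6R)-4-hydroxy-6-methyl-2-oxo-5,6-dihydro-2H-pyran-3-yl]-4-methyl-7-oxohept-1-en-1-yl]-4-methylhex-2-enoic acid
Conditions: TFA/CH2Cl2 (1:4), 0 °C to rt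
Reagents that add atoms: none
Why: Acidolysis of the tert-butyl ester (loss of the tert-butyl cation as 2-methylpropene) frees the C8' carboxylic acid, and the acyl pyrandione and the electron-poor diene should tolerate cold TFA.

**Compound list**

1 | (R)-citronellal, (3R)-3,7-dimethyloct-6-enal | O=CC[C@H](C)CCC=C(C)C | starting material
2 | (1E,4R)-1-iodo-4,8-dimethylnona-1,7-diene | I/C=C/C[C@H](C)CCC=C(C)C | intermediate
3 | (S)-2-methylbutan-1-ol | CC[C@H](C)CO | starting material
4 | (S)-2-methylbutanal | CC[C@H](C)C=O | intermediate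
5 | (S)-1,1-dibromo-3-methylpent-1-ene | CC[C@H](C)C=C(Br)Br | intermediate
6 | lithium (S)-3-methylpent-1-yn-1-ide (formed in the flask, not isolated) | CC[C@H](C)C#C[Li] | intermediate
7 | bromo[(S)-3-methylpent-1-yn-1-yl]zinc (formed in the flask, not isolated) | CC[C@H](C)C#C[Zn]Br | intermediate
8 | (6R,8E,12S)-2,6,12-trimethyltetradeca-2,8-dien-10-yne | CC[C@H](C)C#C/C=C/C[C@H](C)CCC=C(C)C | intermediate
9 | carbon dioxide | O=C=O | starting material
10 | chlorobis(cyclopentadienyl)[(6R,8E,10E,12S)-2,6,12-trimethyltetradeca-2,8,10-trien-10-yl]zirconium, Zr on C8' cis to the new C9'–H (formed in the flask, not isolated) | CC[C@H](C)/C=C(\C=C\C[C@H](C)CCC=C(C)C)[Zr](Cl)(C1C=CC=C1)C1C=CC=C1 | intermediate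
11 | chlorobis(cyclopentadienyl)zirconium carboxylate of acid 12 (formed in the flask, not isolated) | CC[C@H](C)/C=C(\C=C\C[C@H](C)CCC=C(C)C)C(=O)O[Zr](Cl)(C1C=CC=C1)C1C=CC=C1 | intermediate
12 | (2E,4S)-2-[(1E,4R)-4,8-dimethylnona-1,7-dien-1-yl]-4-methylhex-2-enoic acid | CC[C@H](C)/C=C(\C=C\C[C@H](C)CCC=C(C)C)C(=O)O | intermediate
13 | tert-butyl (2E,4S)-2-[(1E,4R)-4,8-dimethylnona-1,7-dien-1-yl]-4-methylhex-2-enoate | CC[C@H](C)/C=C(\C=C\C[C@H](C)CCC=C(C)C)C(=O)OC(C)(C)C | intermediate
14 | tert-butyl (2E,4S)-2-[(1E,4R)-6-(3,3-dimethyloxiran-2-yl)-4-methylhex-1-en-1-yl]-4-methylhex-2-enoate, both epimers at the oxirane CH | CC[C@H](C)/C=C(\C=C\C[C@H](C)CCC1OC1(C)C)C(=O)OC(C)(C)C | intermediate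
15 | tert-butyl (2E,4S)-2-[(1E,4R)-7,8-dihydroxy-4,8-dimethylnon-1-en-1-yl]-4-methylhex-2-enoate, both epimers at the secondary carbinol (formed in the flask, not isolated) | CC[C@H](C)/C=C(\C=C\C[C@H](C)CCC(O)C(C)(C)O)C(=O)OC(C)(C)C | intermediate
16 | tert-butyl (2E,4S)-4-methyl-2-[(1E,4R)-4-methyl-7-oxohept-1-en-1-yl]hex-2-enoate | CC[C@H](C)/C=C(\C=C\C[C@H](C)CCC=O)C(=O)OC(C)(C)C | intermediate
17 | (4R,6E,8E,10S)-8-(tert-butoxycarbonyl)-4,10-dimethyldodeca-6,8-dienoic acid | CC[C@H](C)/C=C(\C=C\C[C@H](C)CCC(=O)O)C(=O)OC(C)(C)C | intermediate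
18 | methyl (R)-3-hydroxybutanoate | C[C@@H](O)CC(=O)OC | starting material
19 | tert-butyl (R)-5-hydroxy-3-oxohexanoate | C[C@@H](O)CC(=O)CC(=O)OC(C)(C)C | intermediate
20 | (R)-6-methyldihydro-2H-pyran-2,4(3H)-dione | C[C@@H]1CC(=O)CC(=O)O1 | intermediate
21 | 4-O-acyl enol ester of dione 20 with acid 17 (formed in the flask, not isolated) | CC[C@H](C)/C=C(\C=C\C[C@H](C)CCC(=O)OC1=CC(=O)O[C@H](C)C1)C(=O)OC(C)(C)C | intermediate
22 | tert-butyl (2E,4S)-2-[(1E,4R)-7-[(6R)-4-hydroxy-6-methyl-2-oxo-5,6-dihydro-2H-pyran-3-yl]-4-methyl-7-oxohept-1-en-1-yl]-4-methylhex-2-enoate | CC[C@H](C)/C=C(\C=C\C[C@H](C)CCC(=O)C1=C(O)C[C@@H](C)OC1=O)C(=O)OC(C)(C)C | intermediate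
23 | (2E,4S)-2-[(1E,4R)-7-[(6R)-4-hydroxy-6-methyl-2-oxo-5,6-dihydro-2H-pyran-3-yl]-4-methyl-7-oxohept-1-en-1-yl]-4-methylhex-2-enoic acid | CC[C@H](C)/C=C(\C=C\C[C@H](C)CCC(=O)C1=C(O)C[C@@H](C)OC1=O)C(=O)O | target

**Step count**

Total: 13 steps. Longest linear sequence: 10 steps (steps 2, 3, 4, 5, 6, 7, 8, 9, 12, 13, from (S)-2-methylbutan-1-ol).

**Steps most likely to fail**

Step 5. Zirconium may settle on C9' instead of C8' (wrong-way hydrometalation), or the hindered dienyl group may transfer to copper too slowly for CO2 capture to compete. The fallback uses known reactions only and forms C7'–C8' by sp2–sp2 coupling with the carboxyl carbon already in place. It sets out from aldehyde 4 and citronellal 1 and rejoins the route at ester 13.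
- Aldehyde 4 would be condensed with tert-butyl bromo(triphenylphosphoranylidene)acetate (CH2Cl2, 0 °C to rt). This is a Wittig reaction of a stabilised ylide, which places the ester trans to the alkyl group, and gives tert-butyl (2Z,4S)-2-bromo-4-methylhex-2-enoate F1.
- Citronellal 1 would be converted by the boron variant of the Takai olefination (Cl2CHBpin, CrCl2, lithium iodide, THF, rt) into 2-[(1E,4R)-4,8-dimethylnona-1,7-dien-1-yl]-4,4,5,5-tetramethyl-1,3,2-dioxaborolane F2.
- Suzuki–Miyaura coupling of F1 with F2 (Pd(PPh3)4, aq K3PO4, THF, 60 °C) proceeds with retention at both alkenes and would give ester 13 directly.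

Step 12. The O-to-C acyl shift may stall at enol ester 21, or the activated acid may be diverted to an N-acylurea. In the fallback the ring is built on the acyl chain instead of the chain being transferred to the ring. It sets out from acid 17 and hydroxy ester 18 and rejoins the route at 22.
- Acid 17 and Meldrum's acid (DCC, DMAP, CH2Cl2) would give tert-butyl (2E,4S)-2-[(1E,4R)-7-(2,2-dimethyl-4,6-dioxo-1,3-dioxan-5-ylidene)-7-hydroxy-4-methylhept-1-en-1-yl]-4-methylhex-2-enoate F3.
- Heating F3 with methyl (R)-3-hydroxybutanoate 18 in toluene at 80 °C (acylketene trapping) would give methyl (3R)-3-{[(6R,8E,10E,12S)-10-(tert-butoxycarbonyl)-6,12-dimethyl-3-oxotetradeca-8,10-dienoyl]oxy}butanoate F4.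
- Lacey–Dieckmann closure of F4 (tetrabutylammonium fluoride in THF, or KOt-Bu in t-BuOH) forms the C3–C4 bond with loss of methanol and would give 22.

Step 1. The E selectivity of the iodo-olefination may erode, and the Z iodide would be carried through the coupling as an inseparable isomer. The fallback sets the geometry by a syn hydrometalation instead. It sets out from citronellal 1 and rejoins the route at iodide 2.
- Seyferth–Gilbert homologation of 1 with the Ohira–Bestmann reagent (dimethyl (1-diazo-2-oxopropyl)phosphonate, K2CO3, MeOH, rt) would give (R)-4,8-dimethylnon-7-en-1-yne F5.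
- Hydrozirconation of the terminal alkyne (Cp2Zr(H)Cl, THF, rt) would give chlorobis(cyclopentadienyl)[(1E,4R)-4,8-dimethylnona-1,7-dien-1-yl]zirconium F6.
- Iodinolysis of F6 with iodine at 0 °C, with retention, would give 2 as a single geometric isomer.

**Further compounds**

F1 | step 5 | tert-butyl (2Z,4S)-2-bromo-4-methylhex-2-enoate | CC[C@H](C)/C=C(\Br)C(=O)OC(C)(C)C
F2 | step 5 | 2-[(1E,4R)-4,8-dimethylnona-1,7-dien-1-yl]-4,4,5,5-tetramethyl-1,3,2-dioxaborolane | CC1(C)OB(/C=C/C[C@H](C)CCC=C(C)C)OC1(C)C
F3 | step 12 | tert-butyl (2E,4S)-2-[(1E,4R)-7-(2,2-dimethyl-4,6-dioxo-1,3-dioxan-5-ylidene)-7-hydroxy-4-methylhept-1-en-1-yl]-4-methylhex-2-enoate | CC[C@H](C)/C=C(\C=C\C[C@H](C)CCC(O)=C1C(=O)OC(C)(C)OC1=O)C(=O)OC(C)(C)C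
F4 | step 12 | methyl (3R)-3-{[(6R,8E,10E,12S)-10-(tert-butoxycarbonyl)-6,12-dimethyl-3-oxotetradeca-8,10-dienoyl]oxy}butanoate | CC[C@H](C)/C=C(\C=C\C[C@H](C)CCC(=O)CC(=O)O[C@H](C)CC(=O)OC)C(=O)OC(C)(C)C
F5 | step 1 | (R)-4,8-dimethylnon-7-en-1-yne | C#CC[C@H](C)CCC=C(C)C
F6 | step 1 | chlorobis(cyclopentadienyl)[(1E,4R)-4,8-dimethylnona-1,7-dien-1-yl]zirconium | Cl[Zr](/C=C/C[C@H](C)CCC=C(C)C)(C1C=CC=C1)C1C=CC=C1
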